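Cuts: first the acyl–O bonds at O7 and O9 and the enone (back to a C1 silyl ether and a C3 exocyclic methylene). Then C7–C8 and C8–C9 are cut together, which removes C8 and leaves a six-membered 7,9-dione with a C7–C9 bond. Then C7–C9 (pinacol), C5–C6 (tethered ester aldol), C4–C10 plus C5–C11 ([2+2]) and C1–C2 (vinylogous aldol).
Enabling feature: in the seven-membered ring (C5–C6–C7–C8–C9–C10, closed through C4 or C11) C8 is the only CH2. It lies between the two oxygen-bearing carbons C7 and C9, whose outer neighbours C6 (CMe2) and C10 (methyl-bearing cyclobutane carbon) are quaternary. The ring is therefore a non-enolisable six-membered 1,2-dione plus one inserted carbon.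
Forward: the chain is joined at C1–C2. The cyclobutane and the six-membered ring arise together in a vinylketene–alkene cycloaddition. An isobutyrate on O–C9 delivers C6/C7 to C5 as a bridging lactone, which is recast as the six-membered dione ring. One-carbon insertion gives the seven-membered ring; esters and enone come last.
Stereochemistry: one catalytic asymmetric aldol sets C1 (1S). Allylic 1,3-strain and the E-alkene relay it to C4, C10 and C11 in the [2+2], and the tether and the cage fix C5. C9 comes from an oxazaborolidine reduction and C7 from hydride delivery from O9 (anti). C1 ends as the ketone.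

Key step: step 14

Numbering: longipinane numbering of the target is used for all cage compounds: C1(=O)–C2=C3(CH3)–C4–C5–C6(CH3)2–C7–C8–C9–C10(CH3)–C11, plus the bonds C1–C11, C4–C10 and C5–C11. The cyclobutane is C4–C5–C11–C10, and C15 is the carbon on C3.
Assumption: the (R,R)-form of the bisphosphoramide of step 2 is taken to direct nucleophiles to the Re face of conjugated aldehydes. The (S,S)-form is therefore specified for the Si-face addition needed. If the sense is the reverse, the antipodal catalyst is used and nothing else changes.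

Step 1
Reactants: 1 methyl 3-methylbut-2-enoate
Product: 2 tert-butyl[(1-methoxy-3-methylbuta-1,3-dien-1-yl)oxy]dimethylsilane
Conditions: LDA, THF/DMPU, −78 °C; TBSCl, −78 °C → rt
Reagents that add atoms: tert-butyldimethylsilyl chloride, CC(C)(C)[Si](C)(C)Cl
Why: LDA removes a γ-proton of the senecioate and the extended lithium dienolate is silylated on oxygen (silyl ketene acetal formation), which gives the γ-nucleophilic dienol ether and creates no stereocentre.

Step 2
Reactants: 2 silyl dienol ether; 3 3-methylbut-2-enal
Product: 4 methyl (2E,5S)-5-hydroxy-3,7-dimethylocta-2,6-dienoate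
Conditions: SiCl4 (1.1 equiv), (S,S)-N,N′-bis(3,5-dimethyl-4-oxido-4,5-dihydro-3H-dinaphtho[2,1-d:1′,2′-f][1,3,2]diazaphosphepin-4-yl)-N,N′-dimethylpentane-1,5-diamine (5 mol %), i-Pr2NEt (10 mol %), CH2Cl2, −78 °C; aq. NaHCO3
Reagents that add atoms: 3-methylbut-2-enal (3), CC(C)=CC=O
Why: Catalytic enantioselective vinylogous Mukaiyama aldol addition under Lewis-base activation of SiCl4: the dienol ether reacts only at its γ-carbon, the chiral phosphoramide-bound silicon cation leaves the Si face of the conjugated aldehyde open and thereby sets the 5S carbinol (C1 of the target), and the enoate is formed with E geometry.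

Step 3
Reactants: 4 methyl (2E,5S)-5-hydroxy-3,7-dimethylocta-2,6-dienoate
Product: 5 methyl (2E,5S)-5-(tert-butyldimethylsilyloxy)-3,7-dimethylocta-2,6-dienoate
Conditions: TBSCl, imidazole, DMF, rt
Reagents that add atoms: tert-butyldimethylsilyl chloride, CC(C)(C)[Si](C)(C)Cl
Why: Imidazole-promoted silylation of a secondary allylic alcohol is routine and leaves the carbinol centre and both alkenes unchanged.

Step 4
Reactants: 5 silyl ether
Product: 6 methyl (2E,5S,6E)-5-(tert-butyldimethylsilyloxy)-8-hydroxy-3,7-dimethylocta-2,6-dienoate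
Conditions: SeO2 (0.3 equiv), t-BuOOH (3 equiv), CH2Cl2, 0 °C → rt
Reagents that add atoms: tert-butyl hydroperoxide, CC(C)(C)OO
Why: Riley-type allylic hydroxylation (ene reaction followed by [2,3]-sigmatropic shift) takes place at the electron-rich C6=C7 bond and not at the enoate, and it oxidises the methyl group trans to the chain, so that the 6E alcohol results whose geometry later decides which C10 substituent faces C5.

Step 5
Reactants: 6 hydroxy ester
Product: 7 (2E,5S,6E)-5-(tert-butyldimethylsilyloxy)-8-hydroxy-3,7-dimethylocta-2,6-dienoic acid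
Conditions: LiOH, THF/MeOH/H2O, 40 °C; 1 M HCl to pH 4, 0 °C
Reagents that add atoms: lithium hydroxide, [Li+].[OH-]
Why: Saponification of the methyl enoate with LiOH spares the silyl ether and the allylic alcohol, and mild acidification liberates the acid without ionising the allylic C–O bonds.

Step 6
Reactants: 7 hydroxy acid; 8 2-methylpropanoic (isobutyric) anhydride
Product: 10 (2E,5S,6E)-5-(tert-butyldimethylsilyloxy)-3,7-dimethyl-8-(2-methylpropanoyloxy)octa-2,6-dienoic acid, via mixed anhydride 9 (not isolated)
Conditions: 8 (3 equiv), 4-(dimethylamino)pyridine (10 mol %), pyridine, CH2Cl2, 0 °C → rt; THF/sat. aq. NaHCO3, rt; acidify to pH 4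
Reagents that add atoms: 2-methylpropanoic anhydride (8), CC(C)C(=O)OC(=O)C(C)C
Why: Nucleophile-catalysed acylation esterifies the primary allylic alcohol and turns the carboxyl group into mixed anhydride 9, which bicarbonate hydrolyses at its unconjugated isobutyryl carbonyl far faster than any ester is touched, so that the isobutyrate that carries C6 and C7 is in place on O–C9.

Step 7
Reactants: 10 acyloxy acid
Product: 13 bicyclo[3.1.1]heptan-6-one with C5=O, C3=CH2, 1S-OTBS on the side of the C5 bridge, and C10 bearing CH3 (towards the C1–C3 bridge) and CH2OC(O)CH(CH3)2 (towards C5), via acid chloride 11 (not isolated), via vinylketene 12 (not isolated)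
Conditions: 1-chloro-N,N,2-trimethylprop-1-en-1-amine, CH2Cl2, 0 °C; slow addition to Et3N, toluene, reflux, high dilution
Reagents that add atoms: none
Why: Neutral chloroenamine activation spares the silyl ether, Et3N removes a proton from the C3 methyl group that lies cis to the acyl group, and the resulting vinylketene undergoes the known intramolecular crossed [2+2] cycloaddition with the trisubstituted alkene (ketene carbonyl C5 to the less substituted C11, C4 to C10) with retention of the 6E geometry (C10 methyl cis to C1, C9 towards C5) and on the alkene face dictated by allylic 1,3-strain, because H1 must lie next to the C10 methyl group and the silyloxy group then points away from the ketene, so that the 1S centre fixes C4, C10 and C11.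

Step 8
Reactants: 13 bicyclic ketone
Product: 16 bridged seven-membered lactone (C5–C6(CH3)2–C7(=O)–O–C9H2–C10) carrying O-C(=S)SCH3 on C5, via lithium aldolate 14 (not isolated), via lithium xanthate 15 (not isolated)
Conditions: LDA (1.1 equiv), THF, −78 °C; CS2, −78 → −20 °C; MeI, → rt
Reagents that add atoms: carbon disulfide, S=C=S; iodomethane, CI
Why: Intramolecular ester-enolate aldol addition: the ketone has only bridgehead α-hydrogens and cannot enolise, the lithium enolate of the isobutyrate is held over one face of the strained cyclobutanone by the C9–O tether and so forms C5–C6 on the face of C9 with the alkoxide pointing outward, and the small electrophile CS2 followed by MeI traps the crowded tertiary alkoxide as its xanthate before retro-aldol cleavage or silyl migration can set in.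

Step 9
Reactants: 16 xanthate
Product: 17 (1S)-1-(tert-butyldimethylsilyloxy)-8-oxalongipin-3(15)-en-7-one (bridged lactone with C5–H)
Conditions: Bu3SnH (1.5 equiv), 2,2′-azobis(2-methylpropionitrile) (cat.), toluene, 90 °C
Reagents that add atoms: none
Why: Barton–McCombie deoxygenation: the stannyl radical adds to the thiocarbonyl group much faster than to the 1,1-disubstituted alkene, syn elimination of the tertiary xanthate is impossible because C4 and C11 are bridgeheads and C6 is quaternary, and the caged C5 radical can take up hydrogen only from the outer face, which gives the C5–H configuration of the target.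

Step 10
Reactants: 17 lactone
Product: 18 diol with C(CH3)2CH2OH on C5 and CH2OH on C10, both on the cyclobutane face opposite to the C1–C3 bridge
Conditions: LiAlH4, THF, 0 °C → rt; aqueous work-up
Reagents that add atoms: none
Why: Hydride reduction of a lactone to the diol is reliable even next to a quaternary carbon and touches neither the silyl ether nor the isolated alkene nor any stereocentre.

Step 11
Reactants: 18 diol
Product: 19 dialdehyde (C7H=O on C6, C9H=O on C10)
Conditions: (COCl)2, DMSO, CH2Cl2, −78 °C; Et3N, → 0 °C
Reagents that add atoms: none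
Why: In the Swern oxidation both neopentyl alcohols are activated before base is added, which avoids lactol formation and re-oxidation to the lactone, and the two aldehydes formed have no α-hydrogen and cannot epimerise or self-condense.

Step 12
Reactants: 19 dialdehyde
Product: 20 (1S)-1-(tert-butyldimethylsilyloxy)-8-norlongipin-3(15)-ene-7,9-diol (C7–C9 bond formed; cis-diol expected, configuration at C7 and C9 of no consequence)
Conditions: SmI2 (2.5 equiv), t-BuOH, THF, −78 °C → rt
Reagents that add atoms: none
Why: Intramolecular pinacol coupling with divalent samarium joins two non-enolisable aldehydes that are held side by side on one face of the cyclobutane and closes the six-membered ring irreversibly, and the carbinol configurations set by the chelated diketyl do not matter because both carbons become carbonyl groups in the next step.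

Step 13
Reactants: 20 diol
Product: 21 (1S)-1-(tert-butyldimethylsilyloxy)-8-norlongipin-3(15)-ene-7,9-dione (C7 bonded to C9)
Conditions: (COCl)2, DMSO, CH2Cl2, −78 °C; Et3N, → rt
Reagents that add atoms: none
Why: Swern oxidation converts 1,2-diols into 1,2-diones without C–C cleavage, and the product is stable because C6 and C10 are quaternary and no enol can form.

Step 14
Reactants: 21 nor-dione; 22 trimethylsilyldiazomethane
Product: 24 (1S)-1-(tert-butyldimethylsilyloxy)longipin-3(15)-ene-7,9-dione, via C8-silyl dione 23 (not isolated)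
Conditions: 22 (1.1 equiv), BF3·OEt2 (1.1 equiv), 2,6-di-tert-butyl-4-methylpyridine (0.2 equiv), CH2Cl2, −78 → −40 °C; pH 7 phosphate buffer/THF, rt
Reagents that add atoms: trimethylsilyldiazomethane (22), C[Si](C)(C)C=[N+]=[N-]
Why: BF3 binds one carbonyl oxygen of the s-cis dione, the nucleophilic carbon of 22 adds to that carbonyl group, and in the β-oxido diazonium ion the neighbouring acyl carbon shifts to the CH(SiMe3) carbon anti to the departing N2, so that C7–C8 and C8–C9 are both made while C7–C9 is given up. The C8-silyl 1,3-dione 23 (or its O-silyl enol form after a 1,3-silyl shift) is too poor an electrophile for a second insertion and loses silicon in the buffered work-up. The closest known reaction type is the Lewis-acid-promoted Tiffeneau–Demjanov-type homologation of ketones with diazoalkanes, including carbon insertion between the carbonyl groups of bridged non-enolisable 1,2-diones. The seven-membered ring (the bicyclo[4.1.1]octane part) is formed by one-carbon enlargement of the six-membered ring through a 1,2-shift and not by an end-to-end cyclisation. No stereocentre remains from the step, since C8 ends as CH2 and C1, C4, C5, C10 and C11 are not touched. The step needs acyl migration to win over alkyl migration and over epoxide closure: the only alkyl candidates C6 and C10 are quaternary and would have to move next to the bulky silylated carbon, attack at C7 or at C9 converges on one product, the dione is by far the most electrophilic site, and the hindered pyridine traps protons that could open the cyclobutane next to the alkene.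

Step 15
Reactants: 24 7,9-dione
Product: 25 (1S,9R)-1-(tert-butyldimethylsilyloxy)-9-hydroxylongipin-3(15)-en-7-one
Conditions: (S)-2-methyl-CBS-oxazaborolidine [(3aS)-1-methyl-3,3-diphenyltetrahydro-1H,3H-pyrrolo[1,2-c][1,3,2]oxazaborole] (0.5 equiv), catecholborane (1.2 equiv), toluene, −78 → −40 °C; MeOH, pH 7 buffer
Reagents that add atoms: none
Why: Corey–Bakshi–Shibata reduction: the oxazaborolidine binds the carbonyl lone pair on the side of the small C8H2 group and delivers hydride to the face that gives the 9R alcohol, as it does for tert-alkyl methyl ketones, while C9, whose quaternary neighbour C10 is tied back in the cyclobutane, is more open than C7, which is flanked on both faces by the C6 methyl groups, and catecholborane at low temperature leaves the alkene alone.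

Step 16
Reactants: 25 hydroxy ketone; 3 3-methylbut-2-enal
Product: 26 (1S,7R,9R)-1-(tert-butyldimethylsilyloxy)-7-hydroxylongipin-3(15)-en-9-yl 3-methylbut-2-enoate
Conditions: SmI2 (0.3 equiv), 3 (6 equiv), THF, −10 °C → rt
Reagents that add atoms: 3-methylbut-2-enal (3), CC(C)=CC=O
Why: Evans–Tishchenko reduction: the 9-OH forms a samarium-bound hemiacetal with the aldehyde and hands its hydride across the ring to the face of C7=O on which O9 stands, so that the new 7-OH is anti (7R) and the oxidised aldehyde stays on O9 as the senecioate, which tells the two oxygens apart in one step.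

Step 17
Reactants: 26 hydroxy ester; 27 (E)-2-methylbut-2-enoyl (tigloyl) chloride
Product: 28 (1S,7R,9R)-1-(tert-butyldimethylsilyloxy)-9-(3-methylbut-2-enoyloxy)longipin-3(15)-en-7-yl (E)-2-methylbut-2-enoate
Conditions: 27 (5 equiv), 4-(dimethylamino)pyridine (0.3 equiv), pyridine, 60 °C
Reagents that add atoms: (E)-2-methylbut-2-enoyl chloride (27), C/C=C(\C)C(Cl)=O
Why: Nucleophile-catalysed acylation of the hindered 7-OH with the stable E acid chloride in pyridine avoids the ketene pathway that stronger amine bases open, and the trans arrangement of O7 and O9 rules out acyl migration.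

Step 18
Reactants: 28 diester silyl ether
Product: 29 (1S,7R,9R)-1-hydroxy-9-(3-methylbut-2-enoyloxy)longipin-3(15)-en-7-yl (E)-2-methylbut-2-enoate
Conditions: HF·pyridine, pyridine, THF, 0 °C → rt
Reagents that add atoms: none
Why: Buffered fluoride cleavage of the secondary silyl ether is mild enough for both enoates and for the exocyclic alkene, and O1 lies on the other face of the cyclobutane from O9, so no acyl shift can follow.

Step 19
Reactants: 29 alcohol
Product: 31 (7R,9R)-9-(3-methylbut-2-enoyloxy)-1-oxolongipin-2-en-7-yl (E)-2-methylbut-2-enoate (target), via unconjugated enone 30 (not isolated)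
Conditions: Dess–Martin periodinane, pyridine, CH2Cl2, 0 °C → rt; aqueous wash; 1,8-diazabicyclo[5.4.0]undec-7-ene (0.2 equiv), CH2Cl2, rt
Reagents that add atoms: none
Why: Dess–Martin oxidation gives the β,γ-unsaturated ketone, whose doubly activated C2 protons allow base-catalysed migration of the exocyclic double bond into conjugation (C2=C3 with the C3 methyl group), while C11 is a bridgehead and cannot epimerise.

Compound list
1 | methyl 3-methylbut-2-enoate | COC(=O)C=C(C)C | starting material
2 | tert-butyl[(1-methoxy-3-methylbuta-1,3-dien-1-yl)oxy]dimethylsilane (ketene acetal geometry of no consequence) | COC(=CC(C)=C)O[Si](C)(C)C(C)(C)C | intermediate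
3 | 3-methylbut-2-enal | CC(C)=CC=O | starting material
4 | methyl (2E,5S)-5-hydroxy-3,7-dimethylocta-2,6-dienoate | COC(=O)/C=C(\C)C[C@H](O)C=C(C)C | intermediate
5 | methyl (2E,5S)-5-(tert-butyldimethylsilyloxy)-3,7-dimethylocta-2,6-dienoate | COC(=O)/C=C(\C)C[C@H](O[Si](C)(C)C(C)(C)C)C=C(C)C | intermediate
6 | methyl (2E,5S,6E)-5-(tert-butyldimethylsilyloxy)-8-hydroxy-3,7-dimethylocta-2,6-dienoate | COC(=O)/C=C(\C)C[C@H](O[Si](C)(C)C(C)(C)C)/C=C(\C)CO | intermediate
7 | (2E,5S,6E)-5-(tert-butyldimethylsilyloxy)-8-hydroxy-3,7-dimethylocta-2,6-dienoic acid | OC(=O)/C=C(\C)C[C@H](O[Si](C)(C)C(C)(C)C)/C=C(\C)CO | intermediate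
8 | 2-methylpropanoic anhydride | CC(C)C(=O)OC(=O)C(C)C | starting material
9 | mixed 2-methylpropanoic anhydride of acid 10 (not isolated) | CC(C)C(=O)OC(=O)/C=C(\C)C[C@H](O[Si](C)(C)C(C)(C)C)/C=C(\C)COC(=O)C(C)C | intermediate
10 | (2E,5S,6E)-5-(tert-butyldimethylsilyloxy)-3,7-dimethyl-8-(2-methylpropanoyloxy)octa-2,6-dienoic acid | OC(=O)/C=C(\C)C[C@H](O[Si](C)(C)C(C)(C)C)/C=C(\C)COC(=O)C(C)C | intermediate
11 | acid chloride of 10 (not isolated) | ClC(=O)/C=C(\C)C[C@H](O[Si](C)(C)C(C)(C)C)/C=C(\C)COC(=O)C(C)C | intermediate
12 | vinylketene from 11 (not isolated) | O=C=CC(=C)C[C@H](O[Si](C)(C)C(C)(C)C)/C=C(\C)COC(=O)C(C)C | intermediate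
13 | [4-(tert-butyldimethylsilyloxy)-7-methyl-2-methylidene-6-oxobicyclo[3.1.1]heptan-7-yl]methyl 2-methylpropanoate (1S; C10 methyl towards the C1–C3 bridge) | CC(C)C(=O)OC[C@@]2(C)[C@@H]3[C@@H](O[Si](C)(C)C(C)(C)C)CC(=C)[C@H]2C3=O | intermediate
14 | lithium C5-alkoxide of the bridged lactone (not isolated) | O=C1OC[C@@]2(C)[C@@H]3[C@@H](O[Si](C)(C)C(C)(C)C)CC(=C)[C@H]2[C@]3([O-])C1(C)C.[Li+] | intermediate
15 | lithium C5-O-dithiocarbonate of the bridged lactone (not isolated) | O=C1OC[C@@]2(C)[C@@H]3[C@@H](O[Si](C)(C)C(C)(C)C)CC(=C)[C@H]2[C@]3(OC(=S)[S-])C1(C)C.[Li+] | intermediate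
16 | C5-O-(methylsulfanylthiocarbonyl) bridged lactone | O=C1OC[C@@]2(C)[C@@H]3[C@@H](O[Si](C)(C)C(C)(C)C)CC(=C)[C@H]2[C@]3(OC(=S)SC)C1(C)C | intermediate
17 | (1S)-1-(tert-butyldimethylsilyloxy)-8-oxalongipin-3(15)-en-7-one | O=C1OC[C@@]2(C)[C@@H]3[C@@H](O[Si](C)(C)C(C)(C)C)CC(=C)[C@H]2[C@@H]3C1(C)C | intermediate
18 | seco-diol (C7H2OH on C6, C9H2OH on C10) | OC[C@@]2(C)[C@@H]3[C@@H](O[Si](C)(C)C(C)(C)C)CC(=C)[C@H]2[C@@H]3C(C)(C)CO | intermediate
19 | seco-dialdehyde | O=C[C@@]2(C)[C@@H]3[C@@H](O[Si](C)(C)C(C)(C)C)CC(=C)[C@H]2[C@@H]3C(C)(C)C=O | intermediate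
20 | (1S)-1-(tert-butyldimethylsilyloxy)-8-norlongipin-3(15)-ene-7,9-diol (C7, C9 not defined) | OC1C(O)[C@@]2(C)[C@@H]3[C@@H](O[Si](C)(C)C(C)(C)C)CC(=C)[C@H]2[C@@H]3C1(C)C | intermediate
21 | (1S)-1-(tert-butyldimethylsilyloxy)-8-norlongipin-3(15)-ene-7,9-dione | O=C1C(=O)[C@@]2(C)[C@@H]3[C@@H](O[Si](C)(C)C(C)(C)C)CC(=C)[C@H]2[C@@H]3C1(C)C | intermediate
22 | trimethylsilyldiazomethane | C[Si](C)(C)C=[N+]=[N-] | starting material
23 | 8-trimethylsilyl derivative of 24 (C8 not defined; not isolated) | O=C1C([Si](C)(C)C)C(=O)[C@@]2(C)[C@@H]3[C@@H](O[Si](C)(C)C(C)(C)C)CC(=C)[C@H]2[C@@H]3C1(C)C | intermediate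
24 | (1S)-1-(tert-butyldimethylsilyloxy)longipin-3(15)-ene-7,9-dione | O=C1CC(=O)[C@@]2(C)[C@@H]3[C@@H](O[Si](C)(C)C(C)(C)C)CC(=C)[C@H]2[C@@H]3C1(C)C | intermediate
25 | (1S,9R)-1-(tert-butyldimethylsilyloxy)-9-hydroxylongipin-3(15)-en-7-one | O=C1C[C@@H](O)[C@@]2(C)[C@@H]3[C@@H](O[Si](C)(C)C(C)(C)C)CC(=C)[C@H]2[C@@H]3C1(C)C | intermediate
26 | (1S,7R,9R)-1-(tert-butyldimethylsilyloxy)-7-hydroxylongipin-3(15)-en-9-yl 3-methylbut-2-enoate | O[C@@H]1C[C@@H](OC(=O)C=C(C)C)[C@@]2(C)[C@@H]3[C@@H](O[Si](C)(C)C(C)(C)C)CC(=C)[C@H]2[C@@H]3C1(C)C | intermediate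
27 | (E)-2-methylbut-2-enoyl chloride | C/C=C(\C)C(Cl)=O | starting material
28 | (1S,7R,9R)-1-(tert-butyldimethylsilyloxy)-9-(3-methylbut-2-enoyloxy)longipin-3(15)-en-7-yl (E)-2-methylbut-2-enoate | C/C=C(\C)C(=O)O[C@@H]1C[C@@H](OC(=O)C=C(C)C)[C@@]2(C)[C@@H]3[C@@H](O[Si](C)(C)C(C)(C)C)CC(=C)[C@H]2[C@@H]3C1(C)C | intermediate
29 | (1S,7R,9R)-1-hydroxy-9-(3-methylbut-2-enoyloxy)longipin-3(15)-en-7-yl (E)-2-methylbut-2-enoate | C/C=C(\C)C(=O)O[C@@H]1C[C@@H](OC(=O)C=C(C)C)[C@@]2(C)[C@@H]3[C@@H](O)CC(=C)[C@H]2[C@@H]3C1(C)C | intermediate
30 | (7R,9R)-9-(3-methylbut-2-enoyloxy)-1-oxolongipin-3(15)-en-7-yl (E)-2-methylbut-2-enoate (not isolated) | C/C=C(\C)C(=O)O[C@@H]1C[C@@H](OC(=O)C=C(C)C)[C@@]2(C)[C@@H]3C(=O)CC(=C)[C@H]2[C@@H]3C1(C)C | intermediate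
31 | (7R,9R)-9-(3-methylbut-2-enoyloxy)-1-oxolongipin-2-en-7-yl (E)-2-methylbut-2-enoate | C/C=C(\C)C(=O)O[C@@H]1C[C@@H](OC(=O)C=C(C)C)[C@@]2(C)[C@@H]3C(=O)C=C(C)[C@H]2[C@@H]3C1(C)C | target

Total step count: 19. Longest linear sequence: 19 steps (1 → 31).

Steps most likely to fail

1. Step 14.
   - What may go wrong: a quaternary alkyl carbon may migrate instead of the acyl carbon. The betaine may collapse to a spiro-epoxide. Acid may open the cyclobutane next to the alkene.
   - Fallback: addition and migration are separated. From 21, ethyl lithiodiazoacetate (ethyl diazoacetate, LDA, THF, −78 °C) should add to the more open C9 carbonyl group to give the α-diazo-β-hydroxy ester F1.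
   - Rh2(OAc)4 (cat.) in CH2Cl2 then expels N2, and the rhodium carbenoid accepts the migrating acyl carbon C7 to give the ring-enlarged ethyl 7,9-dioxo-8-carboxylate F2.
   - Krapcho dealkoxycarbonylation (LiCl, wet DMSO, 130 °C) comes back to the route at 24.

2. Step 15.
   - What may go wrong: hydride may be delivered to the wrong carbonyl group or to both. The reaction may stall through enolisation of the 1,3-dione. The β-hydroxy ketone may undergo retro-aldol opening during work-up.
   - Fallback: the distinction between C7 and C9 is moved from the reduction to the acylation. From 24, excess catecholborane and a full equivalent of the same oxazaborolidine (−40 → 0 °C) should reduce both ketones with the same sense, since both have a quaternary and a CH2 neighbour. This gives the anti (7R,9R)-diol F3.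
   - The less shielded 9-OH is then esterified selectively with 3-methylbut-2-enoic acid under Yamaguchi conditions (2,4,6-trichlorobenzoyl chloride, Et3N, 4-(dimethylamino)pyridine, toluene). The route is rejoined at 26, which also bypasses step 16.

3. Step 7.
   - What may go wrong: the cycloaddition may be slow because the alkene is flanked by two allylic C–O bonds, so that ketene dimerisation and re-addition of HCl take over. Facial selectivity may be eroded at reflux.
   - Fallback: a cationic heterocumulene replaces the ketene. From 10, coupling with pyrrolidine gives the pyrrolidine amide F4.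
   - Tf2O and 2,4,6-collidine in 1,2-dichloroethane should generate the much more electrophilic vinylketeniminium ion. This undergoes the same crossed [2+2] closure to the cyclobutaniminium triflate F5.
   - Hydrolysis with aq. NaHCO3 comes back to the route at 13.

Further compounds
F1 | step 14 | ethyl 2-diazo-2-[(1S)-1-(tert-butyldimethylsilyloxy)-9-hydroxy-7-oxo-8-norlongipin-3(15)-en-9-yl]acetate (C9 not defined) | O=C1C(O)(C(=[N+]=[N-])C(=O)OCC)[C@@]2(C)[C@@H]3[C@@H](O[Si](C)(C)C(C)(C)C)CC(=C)[C@H]2[C@@H]3C1(C)C
F2 | step 14 | ethyl (1S)-1-(tert-butyldimethylsilyloxy)-7,9-dioxolongipin-3(15)-ene-8-carboxylate (C8 not defined) | O=C1C(C(=O)OCC)C(=O)[C@@]2(C)[C@@H]3[C@@H](O[Si](C)(C)C(C)(C)C)CC(=C)[C@H]2[C@@H]3C1(C)C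
F3 | step 15 | (1S,7R,9R)-1-(tert-butyldimethylsilyloxy)longipin-3(15)-ene-7,9-diol | O[C@@H]1C[C@@H](O)[C@@]2(C)[C@@H]3[C@@H](O[Si](C)(C)C(C)(C)C)CC(=C)[C@H]2[C@@H]3C1(C)C
F4 | step 7 | (2E,4S,6E)-4-(tert-butyldimethylsilyloxy)-2,6-dimethyl-8-oxo-8-(pyrrolidin-1-yl)octa-2,6-dien-1-yl 2-methylpropanoate | O=C(N1CCCC1)/C=C(\C)C[C@H](O[Si](C)(C)C(C)(C)C)/C=C(\C)COC(=O)C(C)C
F5 | step 7 | pyrrolidinium-1-ylidene analogue of 13 (C5=N+), trifluoromethanesulfonate | CC(C)C(=O)OC[C@@]2(C)[C@@H]3[C@@H](O[Si](C)(C)C(C)(C)C)CC(=C)[C@H]2C3=[N+]1CCCC1.[O-]S(=O)(=O)C(F)(F)F
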